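**Plan**

- Retrosynthesis (ring numbered C1, aroyl-bearing, then C2, C3=C4 with the homoprenyl chain on C4, C5, and C6, phenyl-bearing; ketone carbon C7): the aryl–C7 bond is cut first (aryllithium plus C7 aldehyde). The ring bond C1–C2 is cut next by a retro-Claisen step that ties C4 to the carboxyl oxygen. The resulting δ-lactone is cut at its vinyl–carbinol and acyl–homoprenyl bonds, back to 3-phenylglutaric anhydride.
- Enabling feature: C7(=O)–C1–C2–C3=C4 is a γ,δ-unsaturated carbonyl unit lying inside the cyclohexene, so the carbocycle can be traded for a 6-vinyl δ-lactone whose ring oxygen sits on C4.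
- Forward: anhydride methanolysis, ketone formation and vinyl addition give the δ-lactone (the only ring at that stage). Its silyl ketene acetal contracts by a [3,3] shift to the cyclohexene acid. The acid is taken to the aldehyde, joined to the aryllithium from protected 5-methoxyresorcinol, oxidised and unmasked.
- Stereochemistry: C6 comes from the catalytic enantioselective opening of the anhydride. C1 is relayed from the lactone carbinol centre (vinyl cis to phenyl gives trans) and is also the thermodynamically preferred epimer next to the carbonyl.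

Key step: step 4

Assumption: the quinine-derived sulfonamide catalyst is taken to open the anhydride to the (R)-hemiester; should the first run show the opposite sense, its quinidine-derived pseudoenantiomer N-[(8R,9R)-6'-methoxycinchonan-9-yl]-3,5-bis(trifluoromethyl)benzenesulfonamide is used under the same conditions and nothing else changes.

**Route**

Step 1
Reactants: 1 3-phenylglutaric anhydride
Product: 2 (R)-5-methoxy-5-oxo-3-phenylpentanoic acid
Conditions: MeOH (10 equiv), N-[(8S,9S)-6'-methoxycinchonan-9-yl]-3,5-bis(trifluoromethyl)benzenesulfonamide (10 mol%), MTBE, rt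
Reagents that add atoms: methanol, CO
Why: Alcoholytic desymmetrisation of a prochiral cyclic anhydride by a bifunctional cinchona catalyst (amine activates methanol, sulfonamide N–H binds one enantiotopic carbonyl) is established for 3-arylglutaric anhydrides and fixes the phenyl-bearing centre that becomes C6, the optical purity being raised by crystallisation of an amine salt if needed.

Step 2
Reactants: 2 (R)-5-methoxy-5-oxo-3-phenylpentanoic acid; 3 5-bromo-2-methylpent-2-ene
Product: 6 methyl (R)-9-methyl-5-oxo-3-phenyldec-8-enoate, via acid chloride 4 (not isolated), via alkylzinc bromide 5 (not isolated)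
Conditions: (a) (COCl)2, DMF (cat.), CH2Cl2, 0 °C → rt, evaporate; (b) 3, Zn dust, LiCl, THF, 40 °C; then 4, Pd(PPh3)4 (5 mol%), THF, 0 °C → rt
Reagents that add atoms: none
Why: Oxalyl chloride with catalytic DMF converts only the free acid into the acid chloride, and Negishi acylation of the primary alkylzinc bromide under zerovalent palladium catalysis stops at the ketone because organozinc reagents attack neither ketones nor esters, the stereocentre being untouched.

Step 3
Reactants: 6 methyl (R)-9-methyl-5-oxo-3-phenyldec-8-enoate; 7 vinylmagnesium bromide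
Product: 9 (4R,6R)-6-ethenyl-6-(4-methylpent-3-en-1-yl)-4-phenyloxan-2-one, via magnesium alkoxide 8 (not isolated)
Conditions: LaCl3·2LiCl, THF, −78 → 0 °C, then rt; SiO2 chromatography
Reagents that add atoms: none
Why: Grignard 1,2-addition, made ketone-selective and less basic by LaCl3·2LiCl, gives a tertiary alkoxide that closes onto the δ-ester by acyl substitution to the six-membered lactone; the remote phenyl centre is expected to give little 1,3-induction, so the carbinol configuration is secured by chromatographic separation of the two C6 epimers, the cis isomer (vinyl and phenyl on the same face) to be identified by an NOE between H-4 and the homoprenyl CH2 that is syn-axial to it.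

Step 4
Reactants: 9 (4R,6R)-6-ethenyl-6-(4-methylpent-3-en-1-yl)-4-phenyloxan-2-one
Product: 12 (1R,6R)-4-(4-methylpent-3-en-1-yl)-6-phenylcyclohex-3-ene-1-carboxylic acid, via silyl ketene acetal 10 (not isolated), via silyl ester 11 (not isolated)
Conditions: LDA, THF, −78 °C; TBSCl, DMPU, −78 °C → rt; toluene, 105 °C; then 1 M aq. HCl, THF, rt
Reagents that add atoms: none
Why: Deprotonation at lactone C3 and O-silylation give the cyclic silyl ketene acetal, whose C3=C2–O1–C6–CH=CH2 array undergoes a concerted [3,3] shift on heating: lactone C3 bonds to the vinyl terminus (C1–C2 of the target), the tertiary allylic C6–O1 bond breaks and the alkene moves to C6=CH (C3=C4 of the target). The closest known reaction type is the Ireland–Claisen ring contraction of alkenyl lactones to carbocyclic acids. The six-membered carbocycle closes through this sigmatropic C–C bond formation itself, via a boat-like, bicyclo[2.2.2]octane-shaped transition state that the lactone ring enforces, with the vinyl group pseudoaxial and reaching across the ring. The single new stereocentre, C1, is controlled by the lactone carbinol carbon: the vinyl group can bond only to the lactone face it occupies, and with phenyl on that same face the phenyl points towards the forming two-carbon bridge and ends up trans to the carboxyl group, giving (1R,6R). The step needs O- rather than C-silylation (TBSCl with DMPU on the lithium enolate) and participation of the vinyl group alone; C3 is the only enolisable position and the homoprenyl alkene cannot reach a six-membered array, and mild acid then frees the acid from its silyl ester.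

Step 5
Reactants: 12 (1R,6R)-4-(4-methylpent-3-en-1-yl)-6-phenylcyclohex-3-ene-1-carboxylic acid
Product: 13 [(1R,6R)-4-(4-methylpent-3-en-1-yl)-6-phenylcyclohex-3-en-1-yl]methanol
Conditions: LiAlH4, THF, 0 °C → rt
Reagents that add atoms: none
Why: Hydride reduction of the carboxylic acid with LiAlH4 gives the primary alcohol and leaves the two unactivated trisubstituted alkenes and both stereocentres alone.

Step 6
Reactants: 13 [(1R,6R)-4-(4-methylpent-3-en-1-yl)-6-phenylcyclohex-3-en-1-yl]methanol
Product: 14 (1R,6R)-4-(4-methylpent-3-en-1-yl)-6-phenylcyclohex-3-ene-1-carbaldehyde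
Conditions: Dess–Martin periodinane (DMP), CH2Cl2, 0 °C → rt
Reagents that add atoms: none
Why: Dess–Martin oxidation stops at the aldehyde under nearly neutral conditions, and C1 already holds the preferred trans arrangement with both ring substituents pseudoequatorial, so enolisation cannot erode it.

Step 7
Reactants: 15 5-methoxyresorcinol
Product: 16 1-methoxy-3,5-bis(methoxymethoxy)benzene
Conditions: MOMCl, i-Pr2NEt, CH2Cl2, 0 °C → rt
Reagents that add atoms: chloromethyl methyl ether, COCCl
Why: Williamson-type O-alkylation of both phenols gives the bis-MOM ether, chosen because MOM groups stabilise an ortho-aryllithium by chelation and are removed by mild acid.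

Step 8
Reactants: 16 1-methoxy-3,5-bis(methoxymethoxy)benzene
Product: 17 2-bromo-1-methoxy-3,5-bis(methoxymethoxy)benzene
Conditions: NBS, CH2Cl2, −78 → 0 °C
Reagents that add atoms: N-bromosuccinimide, O=C1CCC(=O)N1Br
Why: Electrophilic aromatic bromination of the trioxygenated ring is fast at low temperature and stops at the monobromide; the two equivalent positions flanked by OMe and OMOM are favoured statistically and sterically over the one position between the two larger OMOM groups, and any regioisomer is to be removed by chromatography.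

Step 9
Reactants: 14 (1R,6R)-4-(4-methylpent-3-en-1-yl)-6-phenylcyclohex-3-ene-1-carbaldehyde; 17 2-bromo-1-methoxy-3,5-bis(methoxymethoxy)benzene
Product: 19 [2-methoxy-4,6-bis(methoxymethoxy)phenyl][(1R,6R)-4-(4-methylpent-3-en-1-yl)-6-phenylcyclohex-3-en-1-yl]methanol (both carbinol epimers), via aryllithium 18 (not isolated)
Conditions: 17, n-BuLi, THF, −78 °C; then 14, −78 → −20 °C
Reagents that add atoms: none
Why: Bromine–lithium exchange gives the chelation-stabilised aryllithium, which should add to the aldehyde carbonyl faster than it deprotonates C1; the carbinol centre forms without control and is erased in the next step.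

Step 10
Reactants: 19 [2-methoxy-4,6-bis(methoxymethoxy)phenyl][(1R,6R)-4-(4-methylpent-3-en-1-yl)-6-phenylcyclohex-3-en-1-yl]methanol
Product: 20 [2-methoxy-4,6-bis(methoxymethoxy)phenyl][(1R,6R)-4-(4-methylpent-3-en-1-yl)-6-phenylcyclohex-3-en-1-yl]methanone
Conditions: DMP, CH2Cl2, 0 °C → rt; then NaOMe (cat.), MeOH, rt
Reagents that add atoms: none
Why: Dess–Martin oxidation converts the hindered secondary carbinol into the aryl ketone, and brief exposure to catalytic methoxide equilibrates C1 through the enolate to the trans arrangement, correcting any cis epimer carried in from earlier steps.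

Step 11
Reactants: 20 [2-methoxy-4,6-bis(methoxymethoxy)phenyl][(1R,6R)-4-(4-methylpent-3-en-1-yl)-6-phenylcyclohex-3-en-1-yl]methanone
Product: 21 (2,4-dihydroxy-6-methoxyphenyl)[(1R,6R)-4-(4-methylpent-3-en-1-yl)-6-phenylcyclohex-3-en-1-yl]methanone
Conditions: 3 M aq. HCl, MeOH, rt → 40 °C
Reagents that add atoms: none
Why: Acid-catalysed acetal exchange with methanol removes both MOM groups (the one ortho to the ketone first) under conditions that should spare the two trisubstituted alkenes, and in the absence of base C1 is not disturbed.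

**Compound list**

1 | 3-phenylglutaric anhydride (4-phenyloxane-2,6-dione) | O=C1CC(c2ccccc2)CC(=O)O1 | starting material
2 | (R)-5-methoxy-5-oxo-3-phenylpentanoic acid | COC(=O)C[C@H](c1ccccc1)CC(=O)O | intermediate
3 | 5-bromo-2-methylpent-2-ene | CC(C)=CCCBr | starting material
4 | methyl (S)-5-chloro-5-oxo-3-phenylpentanoate | COC(=O)C[C@H](c1ccccc1)CC(=O)Cl | intermediate (not isolated)
5 | (4-methylpent-3-en-1-yl)zinc bromide | CC(C)=CCC[Zn]Br | intermediate (not isolated)
6 | methyl (R)-9-methyl-5-oxo-3-phenyldec-8-enoate | COC(=O)C[C@H](c1ccccc1)CC(=O)CCC=C(C)C | intermediate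
7 | vinylmagnesium bromide | C=C[Mg]Br | starting material
8 | bromomagnesium alkoxide of methyl (3R,5R)-5-ethenyl-5-hydroxy-9-methyl-3-phenyldec-8-enoate | COC(=O)C[C@H](c1ccccc1)C[C@@](O[Mg]Br)(C=C)CCC=C(C)C | intermediate (not isolated)
9 | (4R,6R)-6-ethenyl-6-(4-methylpent-3-en-1-yl)-4-phenyloxan-2-one (vinyl cis to phenyl) | O=C1C[C@H](c2ccccc2)C[C@@](C=C)(CCC=C(C)C)O1 | intermediate
10 | tert-butyl{[(2R,4R)-2-ethenyl-2-(4-methylpent-3-en-1-yl)-4-phenyl-3,4-dihydro-2H-pyran-6-yl]oxy}dimethylsilane | CC(C)(C)[Si](C)(C)OC1=C[C@H](c2ccccc2)C[C@@](C=C)(CCC=C(C)C)O1 | intermediate (not isolated)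
11 | tert-butyldimethylsilyl (1R,6R)-4-(4-methylpent-3-en-1-yl)-6-phenylcyclohex-3-ene-1-carboxylate | CC(C)(C)[Si](C)(C)OC(=O)[C@@H]1CC=C(CCC=C(C)C)C[C@H]1c1ccccc1 | intermediate (not isolated)
12 | (1R,6R)-4-(4-methylpent-3-en-1-yl)-6-phenylcyclohex-3-ene-1-carboxylic acid (trans) | OC(=O)[C@@H]1CC=C(CCC=C(C)C)C[C@H]1c1ccccc1 | intermediate
13 | [(1R,6R)-4-(4-methylpent-3-en-1-yl)-6-phenylcyclohex-3-en-1-yl]methanol | OC[C@@H]1CC=C(CCC=C(C)C)C[C@H]1c1ccccc1 | intermediate
14 | (1R,6R)-4-(4-methylpent-3-en-1-yl)-6-phenylcyclohex-3-ene-1-carbaldehyde | O=C[C@@H]1CC=C(CCC=C(C)C)C[C@H]1c1ccccc1 | intermediate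
15 | 5-methoxyresorcinol (5-methoxybenzene-1,3-diol) | COc1cc(O)cc(O)c1 | starting material
16 | 1-methoxy-3,5-bis(methoxymethoxy)benzene | COCOc1cc(OC)cc(OCOC)c1 | intermediate
17 | 2-bromo-1-methoxy-3,5-bis(methoxymethoxy)benzene | COCOc1cc(OC)c(Br)c(OCOC)c1 | intermediate
18 | [2-methoxy-4,6-bis(methoxymethoxy)phenyl]lithium | [Li]c1c(OC)cc(OCOC)cc1OCOC | intermediate (not isolated)
19 | [2-methoxy-4,6-bis(methoxymethoxy)phenyl][(1R,6R)-4-(4-methylpent-3-en-1-yl)-6-phenylcyclohex-3-en-1-yl]methanol, both carbinol epimers | COCOc1cc(OC)c(C(O)[C@@H]2CC=C(CCC=C(C)C)C[C@H]2c2ccccc2)c(OCOC)c1 | intermediate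
20 | [2-methoxy-4,6-bis(methoxymethoxy)phenyl][(1R,6R)-4-(4-methylpent-3-en-1-yl)-6-phenylcyclohex-3-en-1-yl]methanone | COCOc1cc(OC)c(C(=O)[C@@H]2CC=C(CCC=C(C)C)C[C@H]2c2ccccc2)c(OCOC)c1 | intermediate
21 | (2,4-dihydroxy-6-methoxyphenyl)[(1R,6R)-4-(4-methylpent-3-en-1-yl)-6-phenylcyclohex-3-en-1-yl]methanone | COc1cc(O)cc(O)c1C(=O)[C@@H]1CC=C(CCC=C(C)C)C[C@H]1c1ccccc1 | target

**Count**

Total steps: 11. Longest linear sequence: 9 steps (steps 1 to 6, then 9 to 11); the aryl bromide takes 2 steps (7 and 8) before the union in step 9.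

**Steps most likely to fail, with fallbacks**

Step 3. The vinyl nucleophile may show poor facial selectivity at the ketone, because the only stereocentre sits two atoms away and offers no chelating group; the wanted cis lactone would then be only part of an epimer pair that may also resist separation. The fallback moves the stereochemical burden from the lactone carbinol centre to thermodynamic control at C1.
- It sets out from 9 as the unseparated mixture with its C6 epimer, (4R,6S)-6-ethenyl-6-(4-methylpent-3-en-1-yl)-4-phenyloxan-2-one F1, and carries the mixture through the conditions of steps 4 to 6.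
- F1 passes through its silyl ketene acetal F2 and the cis silyl ester F3 to the cis acid (1S,6R)-4-(4-methylpent-3-en-1-yl)-6-phenylcyclohex-3-ene-1-carboxylic acid F4.
- LiAlH4 then gives the cis alcohol F5, and DMP gives the cis aldehyde F6.
- The aldehyde mixture is stirred with DBU in CH2Cl2. F6, which must place one of its two ring substituents pseudoaxial, should epimerise at C1 through its enolate to the trans aldehyde 14, where the route is rejoined.

Step 4. Silylation may be incomplete or go to carbon, and the ketene acetal may ionise at its tertiary allylic C–O bond and eliminate to open-chain triene acids before the strained boat transition state is reached. The fallback closes the same cyclohexene at its alkene instead, by ring-closing metathesis.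
- It sets out from 6. Wittig methylenation (Ph3P=CH2, THF) gives methyl (3R)-9-methyl-5-methylidene-3-phenyldec-8-enoate F7.
- Enolate allylation (LDA, THF, −78 °C; allyl bromide) gives methyl (3R)-9-methyl-5-methylidene-3-phenyl-2-(prop-2-en-1-yl)dec-8-enoate F8 as both C2 epimers.
- The second-generation Grubbs catalyst (H2IMes)(PCy3)Cl2Ru=CHPh in CH2Cl2 at 40 °C joins the allyl group to the 1,1-disubstituted alkene, giving methyl (6R)-4-(4-methylpent-3-en-1-yl)-6-phenylcyclohex-3-ene-1-carboxylate F9 as C1 epimers.
- NaOMe in MeOH equilibrates these to the trans ester methyl (1R,6R)-4-(4-methylpent-3-en-1-yl)-6-phenylcyclohex-3-ene-1-carboxylate F10.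
- LiOH in THF–water then gives acid 12, where the route is rejoined.

Step 11. During MOM cleavage, protonation of the 1,5-diene formed by the ring alkene and the side-chain alkene may trigger cation–olefin cyclisation or addition of methanol, while conditions gentle enough to avoid this may leave the para MOM group in place. The fallback replaces the acid-labile protection by allyl ethers that come off under neutral palladium catalysis.
- It sets out from 15. Allyl bromide and K2CO3 in acetone give 1-methoxy-3,5-bis(prop-2-en-1-yloxy)benzene F11.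
- NBS in CH2Cl2 at −78 °C gives 2-bromo-1-methoxy-3,5-bis(prop-2-en-1-yloxy)benzene F12.
- n-BuLi in THF at −78 °C gives [2-methoxy-4,6-bis(prop-2-en-1-yloxy)phenyl]lithium F13, which is added to aldehyde 14 to give the bis-allyl carbinol F14.
- DMP gives the bis-allyl ketone F15.
- Pd(PPh3)4 (cat.) with morpholine in THF at rt transfers both allyl groups to the amine and delivers 21, where the route is rejoined.

**Further compounds**

F1 | step 3 | (4R,6S)-6-ethenyl-6-(4-methylpent-3-en-1-yl)-4-phenyloxan-2-one | O=C1C[C@H](c2ccccc2)C[C@](C=C)(CCC=C(C)C)O1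
F2 | step 3 | tert-butyl{[(2S,4R)-2-ethenyl-2-(4-methylpent-3-en-1-yl)-4-phenyl-3,4-dihydro-2H-pyran-6-yl]oxy}dimethylsilane | CC(C)(C)[Si](C)(C)OC1=C[C@H](c2ccccc2)C[C@](C=C)(CCC=C(C)C)O1
F3 | step 3 | tert-butyldimethylsilyl (1S,6R)-4-(4-methylpent-3-en-1-yl)-6-phenylcyclohex-3-ene-1-carboxylate | CC(C)(C)[Si](C)(C)OC(=O)[C@H]1CC=C(CCC=C(C)C)C[C@H]1c1ccccc1
F4 | step 3 | (1S,6R)-4-(4-methylpent-3-en-1-yl)-6-phenylcyclohex-3-ene-1-carboxylic acid | OC(=O)[C@H]1CC=C(CCC=C(C)C)C[C@H]1c1ccccc1
F5 | step 3 | [(1S,6R)-4-(4-methylpent-3-en-1-yl)-6-phenylcyclohex-3-en-1-yl]methanol | OC[C@H]1CC=C(CCC=C(C)C)C[C@H]1c1ccccc1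
F6 | step 3 | (1S,6R)-4-(4-methylpent-3-en-1-yl)-6-phenylcyclohex-3-ene-1-carbaldehyde | O=C[C@H]1CC=C(CCC=C(C)C)C[C@H]1c1ccccc1
F7 | step 4 | methyl (3R)-9-methyl-5-methylidene-3-phenyldec-8-enoate | COC(=O)C[C@H](c1ccccc1)CC(=C)CCC=C(C)C
F8 | step 4 | methyl (3R)-9-methyl-5-methylidene-3-phenyl-2-(prop-2-en-1-yl)dec-8-enoate, both C2 epimers | COC(=O)C(CC=C)[C@H](c1ccccc1)CC(=C)CCC=C(C)C
F9 | step 4 | methyl (6R)-4-(4-methylpent-3-en-1-yl)-6-phenylcyclohex-3-ene-1-carboxylate, both C1 epimers | COC(=O)C1CC=C(CCC=C(C)C)C[C@H]1c1ccccc1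
F10 | step 4 | methyl (1R,6R)-4-(4-methylpent-3-en-1-yl)-6-phenylcyclohex-3-ene-1-carboxylate | COC(=O)[C@@H]1CC=C(CCC=C(C)C)C[C@H]1c1ccccc1
F11 | step 11 | 1-methoxy-3,5-bis(prop-2-en-1-yloxy)benzene | COc1cc(OCC=C)cc(OCC=C)c1
F12 | step 11 | 2-bromo-1-methoxy-3,5-bis(prop-2-en-1-yloxy)benzene | COc1cc(OCC=C)cc(OCC=C)c1Br
F13 | step 11 | [2-methoxy-4,6-bis(prop-2-en-1-yloxy)phenyl]lithium | [Li]c1c(OC)cc(OCC=C)cc1OCC=C
F14 | step 11 | [2-methoxy-4,6-bis(prop-2-en-1-yloxy)phenyl][(1R,6R)-4-(4-methylpent-3-en-1-yl)-6-phenylcyclohex-3-en-1-yl]methanol, both carbinol epimers | COc1cc(OCC=C)cc(OCC=C)c1C(O)[C@@H]1CC=C(CCC=C(C)C)C[C@H]1c1ccccc1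
F15 | step 11 | [2-methoxy-4,6-bis(prop-2-en-1-yloxy)phenyl][(1R,6R)-4-(4-methylpent-3-en-1-yl)-6-phenylcyclohex-3-en-1-yl]methanone | COc1cc(OCC=C)cc(OCC=C)c1C(=O)[C@@H]1CC=C(CCC=C(C)C)C[C@H]1c1ccccc1
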